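Ring B, the lactone, is cut at C2–O1 and C2–C3, so that C2 is supplied by carbon monoxide. The feature used is the O1–C2(=O)–C3H2–C4H(Ph)(ring A) array, which is what results when hydrogen and an acyl group are added across a 1,1-diarylethene. One palladium-catalysed asymmetric cyclocarbonylation should therefore close ring B, make both bonds to C2 and set C4. Its precursor is an acylphloroglucinol with a 1-phenylvinyl group beside the hydroxyl para to the acyl group; the two hydroxyls ortho to the acyl group are benzyl ethers, so only one lactone can form. Hydrogenolysis and geminal C8 prenylation of ring A then finish the target.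

Key step: step 6

Remarks on the chemistry:
- Chromen-2-one numbering is used throughout, also for the open precursors: ring A is C4a, C5, C6, C7, C8, C8a; ring B is O1, C2, C3, C4, C4a, C8a.
- In a free triol, the alkene-bearing carbon C4a is flanked by two hydroxyls, and the ketone can hydrogen-bond to either ortho hydroxyl, so both could lactonise. The oxygens on C5 and C7 are therefore benzyl ethers from starting material 4 onward. Compounds 11 and 13 are the C5,C7-di-O-benzyl ethers of the triol precursor and of lactone 14.
- Which hand of the bisphosphine leads to 4S cannot be predicted with confidence. A first run shows the sense and settles the choice.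
- Starting materials 1, 4, 10, 12 and 15 are catalogue compounds.

Step 1
Reactants: 1 (R)-2-methylbutanoic acid
Product: 3 (2R)-N-methoxy-N,2-dimethylbutanamide, via acyl imidazolide 2 (not isolated)
Conditions: CDI, CH2Cl2, 0 °C to rt; then MeNH(OMe)·HCl, rt
Reagents that add atoms: N,O-dimethylhydroxylamine hydrochloride, SMILES CNOC.Cl
Why: Weinreb amide formation through the acyl imidazolide is a mild amidation that avoids an acid chloride or ketene, so the alpha stereocenter should stay R.

Step 2
Reactants: 4 3,5-bis(benzyloxy)phenol
Product: 5 [3,5-bis(benzyloxy)phenoxy]tri(propan-2-yl)silane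
Conditions: TIPSCl, imidazole, DMF, rt
Reagents that add atoms: chlorotri(propan-2-yl)silane (TIPSCl), SMILES CC(C)[Si](Cl)(C(C)C)C(C)C
Why: Silyl ether formation at the only free phenol masks the acidic OH for the lithiation, and the bulky, poorly coordinating silyloxy group keeps the base away from the two carbons next to it.

Step 3
Reactants: 5 [3,5-bis(benzyloxy)phenoxy]tri(propan-2-yl)silane; 3 (2R)-N-methoxy-N,2-dimethylbutanamide
Product: 8 (2R)-1-[2,6-bis(benzyloxy)-4-hydroxyphenyl]-2-methylbutan-1-one, via aryllithium 6 (not isolated), via silyl ketone 7 (not isolated)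
Conditions: n-BuLi, THF, 0 °C; 3, −78 °C to 0 °C; AcOH; then TBAF (excess), rt
Reagents that add atoms: none
Why: Directed ortho-metalation should occur at the carbon flanked by both benzyloxy groups, the aryllithium then adds once to the amide (Weinreb ketone synthesis, in which the chelated tetrahedral adduct shields the alpha stereocenter from base until the acidic quench), and fluoride cleaves the aryl silyl ether in the same flask.

Step 4
Reactants: 8 (2R)-1-[2,6-bis(benzyloxy)-4-hydroxyphenyl]-2-methylbutan-1-one
Product: 9 (2R)-1-[2,6-bis(benzyloxy)-4-hydroxy-3-iodophenyl]-2-methylbutan-1-one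
Conditions: NIS (1.0 equiv), MeCN, 0 °C, dark
Reagents that add atoms: N-iodosuccinimide, SMILES O=C1CCC(=O)N1I
Why: Electrophilic aromatic iodination can only reach the two equivalent ring CH positions ortho to the free phenol, and one equivalent of reagent at low temperature should stop at the mono-iodide.

Step 5
Reactants: 9 (2R)-1-[2,6-bis(benzyloxy)-4-hydroxy-3-iodophenyl]-2-methylbutan-1-one; 10 4,4,5,5-tetramethyl-2-(1-phenylethenyl)-1,3,2-dioxaborolane
Product: 11 (2R)-1-[2,6-bis(benzyloxy)-4-hydroxy-3-(1-phenylethenyl)phenyl]-2-methylbutan-1-one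
Conditions: Pd(OAc)2 (3 mol%), SPhos (6 mol%), K3PO4, toluene/H2O, 80 °C
Reagents that add atoms: none
Why: Suzuki–Miyaura coupling with a bulky biarylphosphine is the standard solution for di-ortho-substituted aryl iodides and tolerates the free phenol, while the para phenoxide formed under the basic conditions makes the ketone less prone to enolise, so the side-chain stereocenter should hold.

Step 6
Reactants: 11 (2R)-1-[2,6-bis(benzyloxy)-4-hydroxy-3-(1-phenylethenyl)phenyl]-2-methylbutan-1-one; 12 carbon monoxide
Product: 13 (4S)-5,7-bis(benzyloxy)-6-[(2R)-2-methylbutanoyl]-4-phenyl-3,4-dihydro-2H-chromen-2-one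
Conditions: CO (30 bar), Pd(OAc)2 (5 mol%), DTBM-SEGPHOS (6 mol%, as the single enantiomer that gives 4S), TsOH·H2O (10 mol%), toluene, 80 °C
Reagents that add atoms: none
Why: Zerovalent palladium formed in situ is protonated to a cationic hydride of divalent palladium, which adds across the 1,1-diarylethene with H going to the diaryl carbon (C4) and Pd to the terminal CH2 (C3); CO insertion gives the acyl palladium, and the neighbouring phenol (the future O1) captures it, forming C2–C3 and C2–O1 and returning zerovalent palladium. The closest known reaction types are the palladium-catalysed cyclocarbonylation of 2-alkenylphenols to 3,4-dihydrocoumarins and the asymmetric anti-Markovnikov hydroesterification of 1,1-disubstituted aryl alkenes. Ring B closes by 6-exo-trig acyl transfer to oxygen, which can equally be seen as C–O reductive elimination from a seven-membered acyl(aryloxy)palladium chelate. C4 is set under catalyst control: the chiral bisphosphine decides which alkene face receives the hydride, and because beta-hydride elimination can reverse that step, the ee should reflect how well the ligand separates the diastereomeric alkyl and acyl palladium species, with no influence expected from the remote R centre. Two selectivities are needed: palladium must go to the terminal carbon, which the 1,1-disubstitution secures because the alternative is a tertiary alkyl palladium leading to a quaternary five-membered lactone, and the acyl group must be taken up by the oxygen para to the ketone, which is secured because the oxygen on C5 is a benzyl ether and the para hydroxyl is the only free one (the ethers also remove the hydroxy-ketone chelate that could bind palladium).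

Step 7
Reactants: 13 (4S)-5,7-bis(benzyloxy)-6-[(2R)-2-methylbutanoyl]-4-phenyl-3,4-dihydro-2H-chromen-2-one
Product: 14 (4S)-5,7-dihydroxy-6-[(2R)-2-methylbutanoyl]-4-phenyl-3,4-dihydro-2H-chromen-2-one
Conditions: H2 (1 atm), Pd/C, EtOAc, rt
Reagents that add atoms: none
Why: Hydrogenolysis of aryl benzyl ethers is neutral and should leave the aryl lactone, the ketone and both stereocenters untouched, since no alkene is present at this stage and no alcohol solvent is used that could open the lactone.

Step 8
Reactants: 14 (4S)-5,7-dihydroxy-6-[(2R)-2-methylbutanoyl]-4-phenyl-3,4-dihydro-2H-chromen-2-one; 15 1-bromo-3-methylbut-2-ene (prenyl bromide)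
Product: 17 (4S)-5-hydroxy-8,8-bis(3-methylbut-2-en-1-yl)-6-[(2R)-2-methylbutanoyl]-4-phenyl-3,4-dihydro-2H-chromene-2,7(8H)-dione, via 8-prenyl phenol 16 (not isolated)
Conditions: NaH (3 equiv), toluene, 0 °C; 15 (2.3 equiv), 0 °C to 40 °C; then 1 M HCl, 0 °C
Reagents that add atoms: none
Why: Alkylative dearomatisation by double C-alkylation of the acylphloroglucinol phenoxide should occur at C8, the only ring carbon bearing hydrogen, first giving the 8-prenyl phenol and then the gem-diprenyl dienone; sodium phenoxides in a non-polar solvent favour C- over O-alkylation, NaH cannot add to the lactone, and the polyanionic ring protects the side-chain alpha CH from deprotonation.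

Compound list
1 | (R)-2-methylbutanoic acid | CC[C@@H](C)C(=O)O | starting material
2 | (2R)-1-(1H-imidazol-1-yl)-2-methylbutan-1-one | CC[C@@H](C)C(=O)n1ccnc1 | intermediate
3 | (2R)-N-methoxy-N,2-dimethylbutanamide | CC[C@@H](C)C(=O)N(C)OC | intermediate
4 | 3,5-bis(benzyloxy)phenol | Oc1cc(OCc2ccccc2)cc(OCc2ccccc2)c1 | starting material
5 | [3,5-bis(benzyloxy)phenoxy]tri(propan-2-yl)silane | CC(C)[Si](Oc1cc(OCc2ccccc2)cc(OCc2ccccc2)c1)(C(C)C)C(C)C | intermediate
6 | {2,6-bis(benzyloxy)-4-[tri(propan-2-yl)silyloxy]phenyl}lithium | [Li]c1c(OCc2ccccc2)cc(O[Si](C(C)C)(C(C)C)C(C)C)cc1OCc1ccccc1 | intermediate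
7 | (2R)-1-{2,6-bis(benzyloxy)-4-[tri(propan-2-yl)silyloxy]phenyl}-2-methylbutan-1-one | CC[C@@H](C)C(=O)c1c(OCc2ccccc2)cc(O[Si](C(C)C)(C(C)C)C(C)C)cc1OCc1ccccc1 | intermediate
8 | (2R)-1-[2,6-bis(benzyloxy)-4-hydroxyphenyl]-2-methylbutan-1-one | CC[C@@H](C)C(=O)c1c(OCc2ccccc2)cc(O)cc1OCc1ccccc1 | intermediate
9 | (2R)-1-[2,6-bis(benzyloxy)-4-hydroxy-3-iodophenyl]-2-methylbutan-1-one | CC[C@@H](C)C(=O)c1c(OCc2ccccc2)cc(O)c(I)c1OCc1ccccc1 | intermediate
10 | 4,4,5,5-tetramethyl-2-(1-phenylethenyl)-1,3,2-dioxaborolane | C=C(c1ccccc1)B1OC(C)(C)C(C)(C)O1 | starting material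
11 | (2R)-1-[2,6-bis(benzyloxy)-4-hydroxy-3-(1-phenylethenyl)phenyl]-2-methylbutan-1-one | CC[C@@H](C)C(=O)c1c(OCc2ccccc2)cc(O)c(C(=C)c2ccccc2)c1OCc1ccccc1 | intermediate
12 | carbon monoxide | [C-]#[O+] | starting material
13 | (4S)-5,7-bis(benzyloxy)-6-[(2R)-2-methylbutanoyl]-4-phenyl-3,4-dihydro-2H-chromen-2-one | CC[C@@H](C)C(=O)c1c(OCc2ccccc2)c2c(cc1OCc1ccccc1)OC(=O)C[C@H]2c1ccccc1 | intermediate
14 | (4S)-5,7-dihydroxy-6-[(2R)-2-methylbutanoyl]-4-phenyl-3,4-dihydro-2H-chromen-2-one | CC[C@@H](C)C(=O)c1c(O)c2c(cc1O)OC(=O)C[C@H]2c1ccccc1 | intermediate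
15 | 1-bromo-3-methylbut-2-ene (prenyl bromide) | CC(C)=CCBr | starting material
16 | (4S)-5,7-dihydroxy-8-(3-methylbut-2-en-1-yl)-6-[(2R)-2-methylbutanoyl]-4-phenyl-3,4-dihydro-2H-chromen-2-one | CC[C@@H](C)C(=O)c1c(O)c2c(c(CC=C(C)C)c1O)OC(=O)C[C@H]2c1ccccc1 | intermediate
17 | (4S)-5-hydroxy-8,8-bis(3-methylbut-2-en-1-yl)-6-[(2R)-2-methylbutanoyl]-4-phenyl-3,4-dihydro-2H-chromene-2,7(8H)-dione | CC[C@@H](C)C(=O)C1=C(O)C2=C(OC(=O)C[C@H]2c2ccccc2)C(CC=C(C)C)(CC=C(C)C)C1=O | target

Total step count: 8. Longest linear sequence: 7 (steps 2 to 8 from compound 4, or steps 1 and 3 to 8 from compound 1).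

Steps most likely to fail

Step 6. The hydride transfer may discriminate poorly between the alkene faces, the phenol and ketone may sequester the catalyst, or the acid co-catalyst may oligomerise the electron-rich alkene. The fallback sets C4 by conjugate addition instead of carbonylation. It sets out from phenol 8: palladium-catalysed hydroarylation of ethyl propiolate with lactonisation (Pd(OAc)2, NaOAc, HCO2H, rt) should give the coumarin 5,7-bis(benzyloxy)-6-[(2R)-2-methylbutanoyl]-2H-chromen-2-one F1, again through the only free hydroxyl. A Hayashi–Miyaura 1,4-addition of phenylboronic acid ([Rh(acac)(C2H4)2], SEGPHOS of the hand that gives 4S, dioxane/H2O, 60 °C) should then place phenyl on C4, and the route is rejoined at compound 13.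

Step 8. O-alkylation may outrun C-alkylation, the second alkylation may stall at the aromatic stage, or the aryl lactone may open during basic handling. The fallback sets out from compound 14: a double Tsuji–Trost allylation (allyl methyl carbonate, Pd(PPh3)4, THF, rt), in which any O-allyl ether is re-ionised by zerovalent palladium and funnelled to carbon, should give (4S)-5-hydroxy-6-[(2R)-2-methylbutanoyl]-4-phenyl-8,8-di(prop-2-en-1-yl)-3,4-dihydro-2H-chromene-2,7(8H)-dione F2. Cross-metathesis with 2-methylbut-2-ene (second-generation Grubbs catalyst, CH2Cl2, 40 °C) should turn both allyl groups into prenyl groups and arrive at target 17.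

Step 3. Benzylic deprotonation with Wittig rearrangement may compete with ring lithiation, or the hindered aryllithium may deprotonate the branched amide and fail to add. The fallback builds the ketone by electrophilic acylation and a protecting-group exchange, setting out from acid 1. Oxalyl chloride with catalytic DMF (CH2Cl2, 0 °C) should give (2R)-2-methylbutanoyl chloride F3. Friedel–Crafts acylation of phloroglucinol (AlCl3, PhNO2/CH2Cl2, rt) should give (2R)-2-methyl-1-(2,4,6-trihydroxyphenyl)butan-1-one F4, whose enantiomeric purity would have to be checked. Silylation of the unchelated, most acidic para hydroxyl (TIPSCl, imidazole, CH2Cl2, 0 °C) should give (2R)-1-{2,6-dihydroxy-4-[tri(propan-2-yl)silyloxy]phenyl}-2-methylbutan-1-one F5. Benzylation of both ortho hydroxyls (BnBr, K2CO3, DMF, 50 °C) returns to the route at silyl ketone 7, which is desilylated with TBAF to compound 8 as in step 3.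

Further compounds
F1 | step 6 | 5,7-bis(benzyloxy)-6-[(2R)-2-methylbutanoyl]-2H-chromen-2-one | CC[C@@H](C)C(=O)c1c(OCc2ccccc2)c2c(cc1OCc1ccccc1)OC(=O)C=C2
F2 | step 8 | (4S)-5-hydroxy-6-[(2R)-2-methylbutanoyl]-4-phenyl-8,8-di(prop-2-en-1-yl)-3,4-dihydro-2H-chromene-2,7(8H)-dione | CC[C@@H](C)C(=O)C1=C(O)C2=C(OC(=O)C[C@H]2c2ccccc2)C(CC=C)(CC=C)C1=O
F3 | step 3 | (2R)-2-methylbutanoyl chloride | CC[C@@H](C)C(=O)Cl
F4 | step 3 | (2R)-2-methyl-1-(2,4,6-trihydroxyphenyl)butan-1-one | CC[C@@H](C)C(=O)c1c(O)cc(O)cc1O
F5 | step 3 | (2R)-1-{2,6-dihydroxy-4-[tri(propan-2-yl)silyloxy]phenyl}-2-methylbutan-1-one | CC[C@@H](C)C(=O)c1c(O)cc(O[Si](C(C)C)(C(C)C)C(C)C)cc1O
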